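**A straight line.** A one-step world starts on a straight line: a steady rate makes target in proportion to time, and the line bends down as the charge is used. The grey run doesn't. It gains 0.00210 M between 0.22 h and 0.54 h, then 0.00400 M over the next 0.320 h, which is more in an equal span.

| flask | substrate | partner | catalyst | time |
|---|---|---|---|---|
| grey | 0.0800 M | 0.0640 M | 4.00 × 10⁻⁴ M |  |
| violet | 0.0320 M | 0.0160 M | 4.00 × 10⁻⁴ M |  |
| red | 0.120 M | 0.0640 M | 4.00 × 10⁻⁴ M |  |
| blue | 0.0800 M | 0.0640 M | 6.00 × 10⁻⁴ M |  |
| amber | 0.0800 M | 0.0640 M | 4.00 × 10⁻⁴ M | 20 h |

| run | time / h | [target] / M |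
|---|---|---|
| grey run | 0.14 | 1 × 10⁻⁴ |
| grey run | 0.22 | 0.0010 |
| grey run | 0.34 | 0.0019 |
| grey run | 0.54 | 0.0031 |
| grey run | 0.86 | 0.0071 |
| grey run | 1.4 | 0.0169 |
| grey run | 2.1 | 0.0295 |
| grey run | 3.4 | 0.0396 |
| violet run | 0.14 | 2 × 10⁻⁴ |
| violet run | 0.22 | 4 × 10⁻⁴ |
| violet run | 0.34 | 7 × 10⁻⁴ |
| violet run | 0.54 | 5 × 10⁻⁴ |
| violet run | 0.86 | 0.0013 |
| violet run | 1.4 | 0.0019 |
| violet run | 2.1 | 0.0026 |
| violet run | 3.4 | 0.0044 |
| red run | 0.14 | 2 × 10⁻⁴ |
| red run | 0.22 | 0.0010 |
| red run | 0.34 | 0.0021 |
| red run | 0.54 | 0.0053 |
| red run | 0.86 | 0.0134 |
| red run | 1.4 | 0.0329 |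
| red run | 2.1 | 0.0457 |
| red run | 3.4 | 0.0518 |
| blue run | 0.14 | 7 × 10⁻⁴ |
| blue run | 0.22 | 9 × 10⁻⁴ |
| blue run | 0.34 | 0.0022 |
| blue run | 0.54 | 0.0052 |
| blue run | 0.86 | 0.0106 |
| blue run | 1.4 | 0.0221 |
| blue run | 2.1 | 0.0338 |
| blue run | 3.4 | 0.0422 |

(standard deviation of a reading: 4 × 10⁻⁴ M)

- Overall: substrate + partner -> target, with catalyst as catalyst.
- Constant volume, constant temperature.
- The analysis sees a species whether free or bound.
- "The second partner" is partner.
- An order is taken over about fifteen percent of the charge, up and down.

1. the power of [catalyst] that the first rate follows, about the charge of the grey run; measure it at two percent of substrate made into target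
2. the power of [substrate] that the first rate follows, about the charge of the grey run; measure it at two percent of substrate made into target (one fixed amount of target, the same in the runs compared)
3. target in the amber run at 20 h, as a share of the substrate charged

**Two routes.** I try the next simplest world: the catalyst supplies a steady seed rate, and target speeds its own making (autocatalysis), so rate = seed + growth × target. This integrates to target + crossover = crossover × exp(growth × time). The equal spans give a growth of 2.01 h⁻¹. They also give a crossover of 0.00132 M, the amount of target at which the self-feeding route matches the seed route. Each difference carries the scatter of two readings, so this is a rough reading.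

**First instants.** Below the crossover the seed leads. The red flask holds 1.50 times the grey substrate, yet at 0.22 h it reads 0.0010 M and grey reads 0.0010 M, so I take the seed in the grey flask to be nearly indifferent to substrate.

**The mark.** Two percent of the grey substrate is 0.00160 M, close to the crossover. There the seed's share of the grey rate is crossover / (crossover + mark) = 0.452. I assume that the seed follows catalyst in the first power and is indifferent to substrate, and that the self-feeding part at fixed target follows substrate in the first power and is indifferent to catalyst. On those assumptions that share is my catalyst order, and the remainder, 0.548, is my substrate order.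

**The middle.** Past the crossover the curve climbs steeply, and the grey flask reaches 0.0169 M at 1.4 h.

**The end.** In the amber flask, charged like grey, partner is the limiting reagent and allows target up to 80.0% of the substrate. Grey's last reading is 0.0396 M at 3.4 h. For 20 h I commit to a share below that ceiling and to nothing closer.

**The check.** The forecast gives 0.6, 0.8 and 55.5%, holding that “an active catalyst builds up during the run”. The flask gives 0.54, 0.60 and 55.4%, where my orders were 0.452 for catalyst and 0.548 for substrate.

    catalyst + substrate → catalyst-substrate complex (1087 L mol⁻¹ h⁻¹)
    catalyst-substrate complex + partner → target + catalyst (171.7 L mol⁻¹ h⁻¹)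
    substrate + partner + target → 2 target (471.6 L² mol⁻² h⁻¹)
    target + partner → side product (4.680 L mol⁻¹ h⁻¹)

**The crossover, carried.** Without the step in which target helps substrate and partner to more target, the grey catalyst order is 1.1 rather than 0.54. So the self-feeding step pulls that order down, and my crossover of 0.00132 M put the seed's grey share at 0.452. The blue flask holds 1.50 times the catalyst, which raises the seed part and leaves the self-feeding part at the same target, so its rate at the mark should be 1.23 times grey's. The rates at the mark, 0.0089 M h⁻¹ in blue and 0.0070 M h⁻¹ in grey, stand at a ratio of 1.27.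

The readings stem from a simulated flask with made-up constants, and the scatter is random.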